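## Retrosynthetic overview

1. Key C–C bond (made last): ring carbon–CHO, by adding a neutral formyl-anion equivalent (a formaldehyde dialkylhydrazone) to the one unsubstituted carbon of an electrophilic ortho-quinone, a vinylogous Stetter-type union of two acceptor carbons; dilute acid then frees the aldehyde and the alcohol.
2. The ortho-quinone comes from a para-hydroxyaryl ester, whose hydroxyl is installed by sterically controlled C–H borylation/oxidation of a 2,6-dimethylphenyl ester; the chain therefore sits on the hindered oxygen from the start and the three ring oxygens never have to be told apart.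
3. Aryl ester and C3 stereocentre together: amine-catalysed asymmetric epoxidation of an (E)-C10 enal, then carbene (Breslow acyl-anion) redox esterification with the phenol in the same flask.
4. Rings: the benzene ring is bought and only oxidised and re-aromatised; the single ring that is made is a transient oxirane (step 1), opened again in the same operation.

Assumption: the (S)-configured diarylprolinol silyl ether is taken to give the (2S,3R)-epoxide (peroxide attack anti to the aryl groups); if the sense were found reversed, the mirror-image catalyst would be used.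

## Route

Step 1
Reactants: 1 (E)-dec-2-enal; 2 2,6-dimethylphenol
Product: 4 2,6-dimethylphenyl (3R)-3-hydroxydecanoate, via epoxy aldehyde 3 (not isolated)
Conditions: (S)-2-[bis(3,5-bis(trifluoromethyl)phenyl)(trimethylsilyloxy)methyl]pyrrolidine (10 mol%), 35% aq. H2O2 (1.3 equiv), CH2Cl2, rt, 4 h; organic layer dried (MgSO4); then 2 (3 equiv), 3-benzyl-4,5-dimethylthiazolium chloride (10 mol%), i-Pr2NEt (0.5 equiv), CH2Cl2, 30 °C, 15 h
Reagents that add atoms: hydrogen peroxide, OO
Why: Iminium-activated nucleophilic epoxidation (Jørgensen type) delivers the peroxide oxygen to the β-carbon face remote from the catalyst's aryl groups and sets C3 as R in the trans-(2S,3R)-epoxide 3, after which the thiazolylidene forms a Breslow intermediate that opens the oxirane at C2 only (C3–O untouched, configuration kept) to an acyl azolium that the phenol captures (Bode redox esterification, run as a one-pot amine/carbene sequence).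

Step 2
Reactants: 4 2,6-dimethylphenyl (3R)-3-hydroxydecanoate
Product: 5 2,6-dimethylphenyl (3R)-3-[(tert-butyldimethylsilyl)oxy]decanoate
Conditions: TBSCl (1.3 equiv), imidazole (2.5 equiv), DMF, rt, 12 h
Reagents that add atoms: tert-butyldimethylsilyl chloride, CC(C)(C)[Si](C)(C)Cl
Why: Standard silyl ether formation (TBSCl/imidazole) shields the secondary alcohol from the pentavalent iodine oxidant of step 4, while the hindered aryl ester and the C3 stereocentre are not touched.

Step 3
Reactants: 5 2,6-dimethylphenyl (3R)-3-[(tert-butyldimethylsilyl)oxy]decanoate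
Product: 7 4-hydroxy-2,6-dimethylphenyl (3R)-3-[(tert-butyldimethylsilyl)oxy]decanoate, via aryl boronate 6 (not isolated)
Conditions: [Ir(OMe)(cod)]2 (1.5 mol%; cod = 1,5-cyclooctadiene), 4,4'-di-tert-butyl-2,2'-bipyridine (3 mol%), B2pin2 (1.0 equiv), THF, 80 °C, 16 h; solvent exchanged; then KHSO5 (as 2KHSO5·KHSO4·K2SO4, 1.1 equiv), acetone–H2O, rt, 10 min
Reagents that add atoms: bis(pinacolato)diboron, CC1(C)OB(OC1(C)C)B1OC(C)(C)C(C)(C)O1 (boron of 6); potassium peroxymonosulfate, OOS(=O)(=O)[O-].[K+] (phenol oxygen of 7)
Why: Iridium-catalysed arene C–H borylation is sterically governed, so only the ring C–H para to the ester oxygen (the one with no ortho substituent) is borylated, and the C–B bond is then oxidised in the same pot to C–OH (one-pot C–H borylation/oxidation), giving the hydroquinone monoester acylated on the hindered oxygen with ester, silyl ether and stereocentre intact.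

Step 4
Reactants: 7 4-hydroxy-2,6-dimethylphenyl (3R)-3-[(tert-butyldimethylsilyl)oxy]decanoate; 8 formaldehyde N,N-dimethylhydrazone
Product: 10 3,4-dihydroxy-5-[(E)-(2,2-dimethylhydrazinylidene)methyl]-2,6-dimethylphenyl (3R)-3-[(tert-butyldimethylsilyl)oxy]decanoate, via ortho-quinone 9 (not isolated)
Conditions: IBX (1.0 equiv), DMF, 0 °C to rt, 1 h; then added to 8 (3 equiv), CH2Cl2, −20 °C to rt, 3 h
Reagents that add atoms: 2-iodoxybenzoic acid (IBX), OI1(=O)OC(=O)c2ccccc12
Why: Proposed new method: 2-iodoxybenzoic acid transfers oxygen to the carbon ortho to the phenol (known regioselective phenol to ortho-quinone oxidation; both ortho positions of 7 are equivalent), and in 9 every ring carbon except C5 is substituted, so the aza-enamine carbon of the hydrazone (a neutral formyl anion equivalent) can give a stable adduct only by 1,6-conjugate attack at C5 (dienone C5=C6–C1=C2–C3=O), after which proton shifts restore the catechol and the conjugated, hydrogen-bonded hydrazone irreversibly, whereas attack at a carbonyl or at a substituted carbon is reversible; the closest known reaction types are the Michael additions of formaldehyde dialkylhydrazones to enones and nitroalkenes and the 1,6-additions of thiols to ortho-quinones, and no new stereocentre is formed.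

Step 5
Reactants: 10 3,4-dihydroxy-5-[(E)-(2,2-dimethylhydrazinylidene)methyl]-2,6-dimethylphenyl (3R)-3-[(tert-butyldimethylsilyl)oxy]decanoate
Product: 11 Penicipurate A, 3-formyl-4,5-dihydroxy-2,6-dimethylphenyl (3R)-3-hydroxydecanoate
Conditions: 2 M aq. HCl–THF (1:2), rt, 12 h
Reagents that add atoms: water, O
Why: Acid hydrolysis of the N,N-dimethylhydrazone (driven by protonation of the liberated hydrazine) releases the aldehyde while the same acid cleaves the secondary silyl ether, the hindered aryl ester being stable to dilute acid at room temperature and C3 not being involved.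

## Compound list

1 | (E)-dec-2-enal | CCCCCCC/C=C/C=O | starting material
2 | 2,6-dimethylphenol | Cc1cccc(C)c1O | starting material
3 | (2S,3R)-3-heptyloxirane-2-carbaldehyde | CCCCCCC[C@H]1O[C@@H]1C=O | intermediate
4 | 2,6-dimethylphenyl (3R)-3-hydroxydecanoate | CCCCCCC[C@@H](O)CC(=O)Oc1c(C)cccc1C | intermediate
5 | 2,6-dimethylphenyl (3R)-3-[(tert-butyldimethylsilyl)oxy]decanoate | CCCCCCC[C@@H](O[Si](C)(C)C(C)(C)C)CC(=O)Oc1c(C)cccc1C | intermediate
6 | 2,6-dimethyl-4-(4,4,5,5-tetramethyl-1,3,2-dioxaborolan-2-yl)phenyl (3R)-3-[(tert-butyldimethylsilyl)oxy]decanoate | CCCCCCC[C@@H](O[Si](C)(C)C(C)(C)C)CC(=O)Oc1c(C)cc(B2OC(C)(C)C(C)(C)O2)cc1C | intermediate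
7 | 4-hydroxy-2,6-dimethylphenyl (3R)-3-[(tert-butyldimethylsilyl)oxy]decanoate | CCCCCCC[C@@H](O[Si](C)(C)C(C)(C)C)CC(=O)Oc1c(C)cc(O)cc1C | intermediate
8 | formaldehyde N,N-dimethylhydrazone | C=NN(C)C | starting material
9 | 2,6-dimethyl-3,4-dioxocyclohexa-1,5-dien-1-yl (3R)-3-[(tert-butyldimethylsilyl)oxy]decanoate | CCCCCCC[C@@H](O[Si](C)(C)C(C)(C)C)CC(=O)OC1=C(C)C(=O)C(=O)C=C1C | intermediate
10 | 3,4-dihydroxy-5-[(E)-(2,2-dimethylhydrazinylidene)methyl]-2,6-dimethylphenyl (3R)-3-[(tert-butyldimethylsilyl)oxy]decanoate | CCCCCCC[C@@H](O[Si](C)(C)C(C)(C)C)CC(=O)Oc1c(C)c(O)c(O)c(/C=N/N(C)C)c1C | intermediate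
11 | Penicipurate A, 3-formyl-4,5-dihydroxy-2,6-dimethylphenyl (3R)-3-hydroxydecanoate | CCCCCCC[C@@H](O)CC(=O)Oc1c(C)c(O)c(O)c(C=O)c1C | target

## Step count and risks

Total steps: 5. Longest linear sequence: 5 (1 → 4 → 5 → 7 → 10 → 11).

**Step 4 (highest risk).** The 1,6-addition is unprecedented for a carbon nucleophile. The hydrazone may instead reduce 9, and unreacted 9 may re-oxidise the product catechol; inverse addition at −20 °C and an aqueous Na2S2O4 wash are the first defences. The fallback sets out from 7 and comes back to the route at 11. The oxidation of 7 with IBX is kept, but 9 is reduced in the same flask with aqueous Na2S2O4 to 3,4-dihydroxy-2,6-dimethylphenyl (3R)-3-[(tert-butyldimethylsilyl)oxy]decanoate F1. The ring is then used as the nucleophile: Rieche formylation (Cl2CHOMe, TiCl4, CH2Cl2, −20 °C) at its only free carbon gives 3-formyl-4,5-dihydroxy-2,6-dimethylphenyl (3R)-3-[(tert-butyldimethylsilyl)oxy]decanoate F2. The acid treatment of step 5 then desilylates this to 11.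

**Step 1.** The hindered phenol may trap the acyl azolium too slowly, giving oligo-esters through the free C3–OH or the acid from residual water or peroxide. The fallback sets out from 1 (together with 2) and comes back at 4. The epoxidation half is kept and 3 is isolated. Pinnick oxidation (NaClO2, NaH2PO4, 2-methyl-2-butene, t-BuOH–H2O) gives (2S,3R)-3-heptyloxirane-2-carboxylic acid F3. Steglich esterification with 2 (DCC, DMAP, CH2Cl2) gives 2,6-dimethylphenyl (2S,3R)-3-heptyloxirane-2-carboxylate F4. SmI2 (THF, 2-(dimethylamino)ethanol, −78 °C) then cleaves the C2–O bond reductively to 4, with C3 again untouched.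

**Step 5.** The ortho-hydroxy hydrazone is stabilised by its hydrogen bond and may need acid strong enough to endanger the aryl ester. The fallback sets out from 10 and comes back at 11. HF·pyridine (THF, 0 °C) first removes the silyl group to give 3,4-dihydroxy-5-[(E)-(2,2-dimethylhydrazinylidene)methyl]-2,6-dimethylphenyl (3R)-3-hydroxydecanoate F5. The aldehyde is then released not by hydrolysis but by transhydrazonation to glyoxylic acid (50% aq. glyoxylic acid, THF, rt), which gives 11.

## Further compounds

F1 | step 4 | 3,4-dihydroxy-2,6-dimethylphenyl (3R)-3-[(tert-butyldimethylsilyl)oxy]decanoate | CCCCCCC[C@@H](O[Si](C)(C)C(C)(C)C)CC(=O)Oc1c(C)c(O)c(O)cc1C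
F2 | step 4 | 3-formyl-4,5-dihydroxy-2,6-dimethylphenyl (3R)-3-[(tert-butyldimethylsilyl)oxy]decanoate | CCCCCCC[C@@H](O[Si](C)(C)C(C)(C)C)CC(=O)Oc1c(C)c(O)c(O)c(C=O)c1C
F3 | step 1 | (2S,3R)-3-heptyloxirane-2-carboxylic acid | CCCCCCC[C@H]1O[C@@H]1C(=O)O
F4 | step 1 | 2,6-dimethylphenyl (2S,3R)-3-heptyloxirane-2-carboxylate | CCCCCCC[C@H]1O[C@@H]1C(=O)Oc1c(C)cccc1C
F5 | step 5 | 3,4-dihydroxy-5-[(E)-(2,2-dimethylhydrazinylidene)methyl]-2,6-dimethylphenyl (3R)-3-hydroxydecanoate | CCCCCCC[C@@H](O)CC(=O)Oc1c(C)c(O)c(O)c(/C=N/N(C)C)c1C
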